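**Retrosynthetic overview**
1. The malate ester C(=O)–O bond is made last, by regioselective opening of (R)-2-(trifluoroacetoxy)succinic anhydride with the primary alcohol of the core acid (2S)-2-[(1S)-1-carboxy-11-hydroxyundecyl]-5-oxooxolane-2-carboxylic acid.
2. The core comes from a 2-(alk-2-en-4-yl)oxolane-2-carboxylate: one RuO4 oxidation turns the ring CH2–O into the lactone C=O and the propenyl group into the CO2H on the CH stereocentre.
3. Key disconnection: the ring O1–C2 bond. An allylic ether oxygen attacks a rhodium carbene made from an acyclic α-diazo ester; the five-membered oxonium ylide then undergoes a [2,3]-sigmatropic shift that forges C2–C1′ and sets both stereocentres by chirality transfer from one (S)-carbinol carbon (from a CBS reduction).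
4. Enabling feature: ring oxygen O1 sits on quaternary C2, which carries its own carboxyl (a latent diazo ester carbon), and C2 is bonded to C1′, whose carboxyl can be a masked vinyl group. O1–C2(CO2R)–C1′–C=C is the homoallylic α-alkoxy ester pattern that an oxonium ylide [2,3] shift produces.
5. Ring order: the oxolane is the only ring built (step 8) and becomes the 5-oxooxolane in step 9; the acyclic precursor is assembled from an (E)-enone, 3-bromopropan-1-ol and methyl acetoacetate.

Key step: step 8

Remark: the hydroxy acid unit of the target is (R)-configured and is taken from (R)-malic acid (D-malic acid); both core centres are (S).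

**Step 1**
Reactants: 1 11-bromoundecan-1-ol
Product: 2 11-hydroxyundecyl 2,2-dimethylpropanoate
Conditions: KO2CC(CH3)3 (1.5 equiv), DMF, 70 °C
Reagents that add atoms: potassium pivalate, CC(C)(C)C(=O)[O-].[K+]
Why: SN2 O-alkylation of the carboxylate by the primary bromide installs a pivalate that tolerates every later base, carbene and oxidation step, while the free hydroxyl is not basic enough to compete.

**Step 2**
Reactants: 2 11-hydroxyundecyl 2,2-dimethylpropanoate
Product: 3 11-oxoundecyl 2,2-dimethylpropanoate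
Conditions: TEMPO (10 mol%), PhI(OAc)2 (1.1 equiv), CH2Cl2, rt
Reagents that add atoms: none
Why: Oxoammonium (TEMPO) oxidation of a primary alcohol should stop cleanly at the aldehyde and leaves the ester untouched.

**Step 3**
Reactants: 3 11-oxoundecyl 2,2-dimethylpropanoate; 4 dimethyl (2-oxopropyl)phosphonate
Product: 5 (11E)-13-oxotetradec-11-en-1-yl 2,2-dimethylpropanoate
Conditions: 4, NaH, THF, 0 °C; then 3, 0 °C → rt
Reagents that add atoms: none
Why: Horner–Wadsworth–Emmons olefination with a stabilised β-keto phosphonate anion should give the E-enone, and the preformed anion leaves no free base to enolise the aldehyde.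

**Step 4**
Reactants: 5 (11E)-13-oxotetradec-11-en-1-yl 2,2-dimethylpropanoate
Product: 6 (11E,13S)-13-hydroxytetradec-11-en-1-yl 2,2-dimethylpropanoate
Conditions: (R)-2-methyl-CBS-oxazaborolidine (15 mol%), catecholborane (1.8 equiv), toluene, −78 °C; aq. NaOH work-up
Reagents that add atoms: none
Why: Corey–Bakshi–Shibata reduction with the alkenyl group as the large substituent should deliver hydride from the (R)-catalyst to the face that gives the (S)-carbinol, and catecholborane at low temperature reduces the ketone 1,2 without hydroborating the alkene or touching the ester.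

**Step 5**
Reactants: 6 (11E,13S)-13-hydroxytetradec-11-en-1-yl 2,2-dimethylpropanoate; 7 3-bromopropan-1-ol
Product: 9 (11E,13S)-13-(3-bromopropoxy)tetradec-11-en-1-yl 2,2-dimethylpropanoate, via 3-bromopropyl trifluoromethanesulfonate 8 (not isolated)
Conditions: 7 (1.6 equiv), (CF3SO2)2O (1.5 equiv), 2,6-di-tert-butyl-4-methylpyridine (3.5 equiv), CH2Cl2, −40 °C; then 6, 0 °C → rt
Reagents that add atoms: none
Why: Etherification of the secondary alcohol by SN2 attack on a primary triflate under a hindered non-nucleophilic base avoids alkoxide (no elimination, no ester exchange), the bromide is far less reactive than the triflate, and the carbinol C–O bond is never broken so the (S) centre is kept.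

**Step 6**
Reactants: 9 (11E,13S)-13-(3-bromopropoxy)tetradec-11-en-1-yl 2,2-dimethylpropanoate; 10 methyl 3-oxobutanoate
Product: 11 methyl 2-acetyl-5-{[(2S,3E)-14-(2,2-dimethylpropanoyloxy)tetradec-3-en-2-yl]oxy}pentanoate (both C2 epimers)
Conditions: 10 (3 equiv), K2CO3, DMF, 50 °C
Reagents that add atoms: none
Why: Acetoacetic ester C-alkylation (SN2 of the stabilised enolate on the primary bromide) attaches the future quaternary carbon with its ester, and excess 10 suppresses dialkylation.

**Step 7**
Reactants: 11 methyl 2-acetyl-5-{[(2S,3E)-14-(2,2-dimethylpropanoyloxy)tetradec-3-en-2-yl]oxy}pentanoate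
Product: 12 methyl 2-diazo-5-{[(2S,3E)-14-(2,2-dimethylpropanoyloxy)tetradec-3-en-2-yl]oxy}pentanoate
Conditions: 4-acetamidobenzenesulfonyl azide (1.3 equiv), DBU (1.5 equiv), MeCN, 0 °C → rt
Reagents that add atoms: 4-acetamidobenzenesulfonyl azide, CC(=O)Nc1ccc(cc1)S(=O)(=O)N=[N+]=[N-]
Why: Regitz deacylative diazo transfer to the α-alkyl β-keto ester should give the α-diazo ester, the acetyl group leaving on the sulfonamide nitrogen, and it removes the scrambled C2 centre.

**Step 8**
Reactants: 12 methyl 2-diazo-5-{[(2S,3E)-14-(2,2-dimethylpropanoyloxy)tetradec-3-en-2-yl]oxy}pentanoate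
Product: 14 methyl (2S)-2-[(2E,4R)-14-(2,2-dimethylpropanoyloxy)tetradec-2-en-4-yl]oxolane-2-carboxylate, via five-membered oxonium ylide 13 (not isolated)
Conditions: Rh2(O2CCPh3)4 (1 mol%), CH2Cl2 (0.02 M), −78 °C → 0 °C
Reagents that add atoms: none
Why: The dirhodium tetracarboxylate (divalent rhodium) expels N2 from 12 to give an electrophilic metal-bound carbene, a lone pair of the ether oxygen five atoms away attacks the carbene carbon so that the oxolane closes by O–C bond formation (ylide 13), and the allyl group then moves from oxygen to the ylide carbon in a suprafacial [2,3]-sigmatropic shift that makes the C2–C bond and transposes the alkene. The closest known reaction type is the tandem oxonium ylide formation/[2,3]-sigmatropic rearrangement of diazo esters and diazo ketones that carry an allyl ether. The ring closes in a five-membered mode (ring atoms O, C2 and the three tether CH2) by addition of a heteroatom to a carbene centre, and the saturated three-carbon tether allows no smaller ring. The CH centre is set by 1,3-chirality transfer from the (S)-carbinol carbon, whose methyl sits pseudo-equatorial in the five-membered envelope transition state (this also gives the E-propenyl group). The quaternary centre is set relative to it by the exo arrangement of the allyl unit, which keeps the methyl and the chain of the E-alkene away from ring C3 and C5 and places the chain over the flat ester enolate. The step needs ylide closure to outrun 1,2-hydride migration from the neighbouring CH2 and C–H insertion, and [2,3] shift to outrun [1,2] shift; the bulky triphenylacetate ligands, the low temperature, the five-atom distance of the ether oxygen and the allylic nature of the migrating group should secure this.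

**Step 9**
Reactants: 14 methyl (2S)-2-[(2E,4R)-14-(2,2-dimethylpropanoyloxy)tetradec-2-en-4-yl]oxolane-2-carboxylate
Product: 15 (2S)-12-(2,2-dimethylpropanoyloxy)-2-[(2S)-2-(methoxycarbonyl)-5-oxooxolan-2-yl]dodecanoic acid
Conditions: RuCl3·xH2O (5 mol%), NaIO4 (8 equiv), EtOAc/MeCN/H2O, rt
Reagents that add atoms: sodium periodate, [Na+].[O-]I(=O)(=O)=O (oxygen carried over by RuO4); water, O
Why: RuO4 made in situ (ruthenium tetroxide oxidation) cleaves the disubstituted alkene to the carboxylic acid and oxidises the only CH2 next to the ring oxygen (C2 is quaternary) to the lactone carbonyl, while the acylated chain CH2–O is deactivated and no stereocentre is touched.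

**Step 10**
Reactants: 15 (2S)-12-(2,2-dimethylpropanoyloxy)-2-[(2S)-2-(methoxycarbonyl)-5-oxooxolan-2-yl]dodecanoic acid
Product: 17 (2S)-2-[(1S)-1-carboxy-11-hydroxyundecyl]-5-oxooxolane-2-carboxylic acid, via trilithium (3S,4S)-3,14-dihydroxytetradecane-1,3,4-tricarboxylate 16 (not isolated)
Conditions: LiOH·H2O (8 equiv), THF/MeOH/H2O, 50 °C; then 2 M HCl to pH 1, 40 °C
Reagents that add atoms: lithium hydroxide, [Li+].[OH-]
Why: Saponification cleaves the methyl ester and the pivalate and opens the lactone to a tricarboxylate whose α-hydrogen is not acidic, so the CH centre should not epimerise, and acidification recloses only the five-membered lactone because the tertiary hydroxyl reaches no other carboxyl in an unstrained ring (lactonisation).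

**Step 11**
Reactants: 18 (R)-malic acid
Product: 19 (3R)-2,5-dioxooxolan-3-yl 2,2,2-trifluoroacetate
Conditions: (CF3CO)2O (5 equiv, neat), 0 °C → rt; evaporate to dryness
Reagents that add atoms: trifluoroacetic anhydride, O=C(OC(=O)C(F)(F)F)C(F)(F)F
Why: Trifluoroacetic anhydride acylates the hydroxyl and dehydrates the diacid to the cyclic anhydride (mixed-anhydride cyclodehydration) without touching the stereocentre, and thorough evaporation removes the excess reagent so that it cannot activate the acids of 17.

**Step 12**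
Reactants: 17 (2S)-2-[(1S)-1-carboxy-11-hydroxyundecyl]-5-oxooxolane-2-carboxylic acid; 19 (3R)-2,5-dioxooxolan-3-yl 2,2,2-trifluoroacetate
Product: 21 (2S)-2-[(1S)-1-carboxy-11-{[(2R)-3-carboxy-2-hydroxypropanoyl]oxy}undecyl]-5-oxooxolane-2-carboxylic acid, via O-trifluoroacetyl ester 20 (not isolated)
Conditions: 19 (2.5 equiv), THF, 0 °C → rt; then H2O/THF, rt; reversed-phase chromatography
Reagents that add atoms: none
Why: Regioselective alcoholysis of the unsymmetrical anhydride takes place at the more electrophilic carbonyl next to the trifluoroacetoxy-bearing carbon, which gives the 1-ester with the 4-carboxyl free, and water then hydrolyses the labile trifluoroacetate and any excess anhydride without touching the new ester, the lactone or the (R) centre.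

**Compound list**
1 | 11-bromoundecan-1-ol | OCCCCCCCCCCCBr | starting material
2 | 11-hydroxyundecyl 2,2-dimethylpropanoate | OCCCCCCCCCCCOC(=O)C(C)(C)C | intermediate
3 | 11-oxoundecyl 2,2-dimethylpropanoate | O=CCCCCCCCCCCOC(=O)C(C)(C)C | intermediate
4 | dimethyl (2-oxopropyl)phosphonate | CC(=O)CP(=O)(OC)OC | starting material
5 | (11E)-13-oxotetradec-11-en-1-yl 2,2-dimethylpropanoate | CC(=O)/C=C/CCCCCCCCCCOC(=O)C(C)(C)C | intermediate
6 | (11E,13S)-13-hydroxytetradec-11-en-1-yl 2,2-dimethylpropanoate | C[C@H](O)/C=C/CCCCCCCCCCOC(=O)C(C)(C)C | intermediate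
7 | 3-bromopropan-1-ol | OCCCBr | starting material
8 | 3-bromopropyl trifluoromethanesulfonate | BrCCCOS(=O)(=O)C(F)(F)F | intermediate
9 | (11E,13S)-13-(3-bromopropoxy)tetradec-11-en-1-yl 2,2-dimethylpropanoate | BrCCCO[C@@H](C)/C=C/CCCCCCCCCCOC(=O)C(C)(C)C | intermediate
10 | methyl 3-oxobutanoate | CC(=O)CC(=O)OC | starting material
11 | methyl 2-acetyl-5-{[(2S,3E)-14-(2,2-dimethylpropanoyloxy)tetradec-3-en-2-yl]oxy}pentanoate | CC(=O)C(C(=O)OC)CCCO[C@@H](C)/C=C/CCCCCCCCCCOC(=O)C(C)(C)C | intermediate
12 | methyl 2-diazo-5-{[(2S,3E)-14-(2,2-dimethylpropanoyloxy)tetradec-3-en-2-yl]oxy}pentanoate | COC(=O)C(=[N+]=[N-])CCCO[C@@H](C)/C=C/CCCCCCCCCCOC(=O)C(C)(C)C | intermediate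
13 | 1-[(2S,3E)-14-(2,2-dimethylpropanoyloxy)tetradec-3-en-2-yl]-2-(methoxycarbonyl)oxolan-1-ium-2-ide | COC(=O)[C-]1CCC[O+]1[C@@H](C)/C=C/CCCCCCCCCCOC(=O)C(C)(C)C | intermediate
14 | methyl (2S)-2-[(2E,4R)-14-(2,2-dimethylpropanoyloxy)tetradec-2-en-4-yl]oxolane-2-carboxylate | CC(C)(C)C(=O)OCCCCCCCCCC[C@H](/C=C/C)[C@]1(C(=O)OC)CCCO1 | intermediate
15 | (2S)-12-(2,2-dimethylpropanoyloxy)-2-[(2S)-2-(methoxycarbonyl)-5-oxooxolan-2-yl]dodecanoic acid | CC(C)(C)C(=O)OCCCCCCCCCC[C@H](C(=O)O)[C@]1(C(=O)OC)CCC(=O)O1 | intermediate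
16 | trilithium (3S,4S)-3,14-dihydroxytetradecane-1,3,4-tricarboxylate | OCCCCCCCCCC[C@H](C(=O)[O-])[C@](O)(C(=O)[O-])CCC(=O)[O-].[Li+].[Li+].[Li+] | intermediate
17 | (2S)-2-[(1S)-1-carboxy-11-hydroxyundecyl]-5-oxooxolane-2-carboxylic acid | OCCCCCCCCCC[C@H](C(=O)O)[C@]1(C(=O)O)CCC(=O)O1 | intermediate
18 | (R)-malic acid, (2R)-2-hydroxybutanedioic acid | O=C(O)C[C@@H](O)C(=O)O | starting material
19 | (3R)-2,5-dioxooxolan-3-yl 2,2,2-trifluoroacetate | O=C1C[C@@H](OC(=O)C(F)(F)F)C(=O)O1 | intermediate
20 | (2S)-2-[(1S)-1-carboxy-11-{[(2R)-3-carboxy-2-(2,2,2-trifluoroacetoxy)propanoyl]oxy}undecyl]-5-oxooxolane-2-carboxylic acid | O=C(O)C[C@@H](OC(=O)C(F)(F)F)C(=O)OCCCCCCCCCC[C@H](C(=O)O)[C@]1(C(=O)O)CCC(=O)O1 | intermediate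
21 | (2S)-2-[(1S)-1-carboxy-11-{[(2R)-3-carboxy-2-hydroxypropanoyl]oxy}undecyl]-5-oxooxolane-2-carboxylic acid | O=C(O)C[C@@H](O)C(=O)OCCCCCCCCCC[C@H](C(=O)O)[C@]1(C(=O)O)CCC(=O)O1 | target

**Step count and risks**
Total steps: 12. Longest linear sequence: 11 steps (steps 1–10 and 12, from 11-bromoundecan-1-ol); step 11 is a one-step side branch.

Steps most likely to fail:

1. Step 8. The rhodium carbene may undergo 1,2-hydride migration from the neighbouring CH2 (giving the enoate) or C–H insertion faster than the ether oxygen closes the ring, and part of the ylide may rearrange through the endo envelope, which would erode the configuration at the quaternary carbon. The fallback sets out from 6 and comes back at 14, and it makes the C2–C bond on a ready-made oxolane instead. Esterification of 6 with commercial oxolane-2-carboxylic acid (DCC, DMAP, CH2Cl2) gives (2S,3E)-14-(2,2-dimethylpropanoyloxy)tetradec-3-en-2-yl oxolane-2-carboxylate F1. LiN(iPr)2 and Me3SiCl in THF at −78 °C give the chelation-controlled O-silyl ketene acetal, [(2S,3E)-14-(2,2-dimethylpropanoyloxy)tetradec-3-en-2-yl]oxy(trimethylsilyloxy)methylideneoxolane F2 (ring oxygen cis to the silyloxy group). On warming, F2 should undergo Ireland–Claisen rearrangement through a chair to trimethylsilyl (2S)-2-[(2E,4R)-14-(2,2-dimethylpropanoyloxy)tetradec-2-en-4-yl]oxolane-2-carboxylate F3, with the same chirality transfer from the (S)-carbinol and the same syn relation of ring oxygen and chain. Aqueous work-up frees (2S)-2-[(2E,4R)-14-(2,2-dimethylpropanoyloxy)tetradec-2-en-4-yl]oxolane-2-carboxylic acid F4, and Me3SiCHN2 in toluene/MeOH gives 14.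

2. Step 9. Oxidation of the ring CH2 may lag behind alkene cleavage, so that long exposure to RuO4 leads to incomplete conversion or to C–H oxidation along the chain. The fallback sets out from 14 and comes back at 15, and it separates the two oxidations. Ozonolysis (O3, CH2Cl2/MeOH, −78 °C; Me2S) gives methyl (2S)-2-[(2S)-12-(2,2-dimethylpropanoyloxy)-1-oxododecan-2-yl]oxolane-2-carboxylate F5. Pinnick oxidation (NaClO2, NaH2PO4, 2-methylbut-2-ene, t-BuOH/H2O) gives (2S)-12-(2,2-dimethylpropanoyloxy)-2-[(2S)-2-(methoxycarbonyl)oxolan-2-yl]dodecanoic acid F6. The ring CH2 next to oxygen is then oxidised on its own with CrO3 in AcOH (hexavalent chromium) to give 15.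

3. Step 12. The two free carboxyl groups of 17 may be activated by the anhydride (mixed or cyclic anhydride formation), or the anhydride may be opened at the wrong carbonyl, giving the isomeric 4-ester. The fallback sets out from 17 and comes back at 21, and it forms the ester by carboxylate alkylation instead of acylation. N,N′-Diisopropyl-O-tert-butylisourea (CH2Cl2, rt) gives di-tert-butyl ester tert-butyl (2S)-2-[(2S)-1-tert-butoxy-12-hydroxy-1-oxododecan-2-yl]-5-oxooxolane-2-carboxylate F7. MsCl/Et3N gives the corresponding primary methanesulfonate, tert-butyl (2S)-2-[(2S)-1-tert-butoxy-12-(methylsulfonyloxy)-1-oxododecan-2-yl]-5-oxooxolane-2-carboxylate F8. Separately, commercial D-aspartic acid 4-tert-butyl ester is deaminated with retention (NaNO2, aq. AcOH, 0 °C) to (2R)-4-tert-butoxy-2-hydroxy-4-oxobutanoic acid F9. The caesium salt of F9 (Cs2CO3, DMF, 50 °C) displaces the methanesulfonate of F8 to give the tri-tert-butyl ester of the target, tert-butyl (2S)-2-[(2S)-1-tert-butoxy-12-{[(2R)-4-tert-butoxy-2-hydroxy-4-oxobutanoyl]oxy}-1-oxododecan-2-yl]-5-oxooxolane-2-carboxylate F10. CF3CO2H/CH2Cl2 then removes the three tert-butyl groups to give 21.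

**Further compounds**
F1 | step 8 | (2S,3E)-14-(2,2-dimethylpropanoyloxy)tetradec-3-en-2-yl oxolane-2-carboxylate | O=C(O[C@@H](C)/C=C/CCCCCCCCCCOC(=O)C(C)(C)C)C1CCCO1
F2 | step 8 | [(2S,3E)-14-(2,2-dimethylpropanoyloxy)tetradec-3-en-2-yl]oxy(trimethylsilyloxy)methylideneoxolane | C[Si](C)(C)O/C(O[C@@H](C)/C=C/CCCCCCCCCCOC(=O)C(C)(C)C)=C1\OCCC1
F3 | step 8 | trimethylsilyl (2S)-2-[(2E,4R)-14-(2,2-dimethylpropanoyloxy)tetradec-2-en-4-yl]oxolane-2-carboxylate | CC(C)(C)C(=O)OCCCCCCCCCC[C@H](/C=C/C)[C@]1(C(=O)O[Si](C)(C)C)CCCO1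
F4 | step 8 | (2S)-2-[(2E,4R)-14-(2,2-dimethylpropanoyloxy)tetradec-2-en-4-yl]oxolane-2-carboxylic acid | CC(C)(C)C(=O)OCCCCCCCCCC[C@H](/C=C/C)[C@]1(C(=O)O)CCCO1
F5 | step 9 | methyl (2S)-2-[(2S)-12-(2,2-dimethylpropanoyloxy)-1-oxododecan-2-yl]oxolane-2-carboxylate | CC(C)(C)C(=O)OCCCCCCCCCC[C@H](C=O)[C@]1(C(=O)OC)CCCO1
F6 | step 9 | (2S)-12-(2,2-dimethylpropanoyloxy)-2-[(2S)-2-(methoxycarbonyl)oxolan-2-yl]dodecanoic acid | CC(C)(C)C(=O)OCCCCCCCCCC[C@H](C(=O)O)[C@]1(C(=O)OC)CCCO1
F7 | step 12 | tert-butyl (2S)-2-[(2S)-1-tert-butoxy-12-hydroxy-1-oxododecan-2-yl]-5-oxooxolane-2-carboxylate | OCCCCCCCCCC[C@H](C(=O)OC(C)(C)C)[C@]1(C(=O)OC(C)(C)C)CCC(=O)O1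
F8 | step 12 | tert-butyl (2S)-2-[(2S)-1-tert-butoxy-12-(methylsulfonyloxy)-1-oxododecan-2-yl]-5-oxooxolane-2-carboxylate | CS(=O)(=O)OCCCCCCCCCC[C@H](C(=O)OC(C)(C)C)[C@]1(C(=O)OC(C)(C)C)CCC(=O)O1
F9 | step 12 | (2R)-4-tert-butoxy-2-hydroxy-4-oxobutanoic acid | CC(C)(C)OC(=O)C[C@@H](O)C(=O)O
F10 | step 12 | tert-butyl (2S)-2-[(2S)-1-tert-butoxy-12-{[(2R)-4-tert-butoxy-2-hydroxy-4-oxobutanoyl]oxy}-1-oxododecan-2-yl]-5-oxooxolane-2-carboxylate | CC(C)(C)OC(=O)C[C@@H](O)C(=O)OCCCCCCCCCC[C@H](C(=O)OC(C)(C)C)[C@]1(C(=O)OC(C)(C)C)CCC(=O)O1
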